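Everything rests on cutting ring A (the cyclohexene) at its allyl ester unit O–C10–C9(Me)=C8, the retron of a halocyclopropane opening. The precursor is a trans-fused five–seven carbocycle whose cyclopentane carries a chloro(methyl)cyclopropane across C8–C10. Silver isovanillate removes the endo chloride, the C8–C10 bond opens, the five-membered ring takes up C9 and becomes a cyclohexenyl cation, and the carboxylate adds at C10. One operation thus makes ring A, the C8=C9 alkene, the ester C–O bond and the C10 stereocentre. The step exploits the quaternary C6 beside C7, which shields C8, and the trans C1–C7 fusion, which directs pseudoaxial attack.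

Key step: step 9

Numbering: the target is numbered as bicyclo[5.4.0]undecane. C1 and C7 are the ring-fusion CH, C2 is C(CH3)OH, C3–C5 are CH2, C6 is C(CH3)2, C8 is =CH, C9 is =C(CH3), C10 is CH–O and C11 is CH2. Ring A is C1, C7–C11; ring B is C1–C7. In the Why lines these labels also denote the same atoms in the precursors.

Assumption: (S)-BINAP is taken to address the same enone face of 4 as it does in unsubstituted cyclic enones. If the sense were opposite, (R)-BINAP would be used.

Step 1
Reactants: 1 4,4-dimethylcyclohex-2-en-1-one; 2 ethyl diazoacetate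
Product: 3 ethyl 5,5-dimethyl-2-oxocyclohept-3-ene-1-carboxylate
Conditions: BF3·OEt2, Et2O, 0 °C to rt
Reagents that add atoms: none
Why: Lewis-acid-promoted diazoacetate homologation (Tiffeneau–Demjanov type) in which the saturated α′-carbon of an enone should migrate rather than the vinylic carbon, so ring B gains its seventh atom beside the carbonyl; the new centre is enolisable and disappears in step 2.

Step 2
Reactants: 3 ethyl 5,5-dimethyl-2-oxocyclohept-3-ene-1-carboxylate
Product: 4 4,4-dimethylcyclohept-2-en-1-one
Conditions: LiCl, H2O, DMSO, 150 °C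
Reagents that add atoms: none
Why: Krapcho dealkoxycarbonylation of a β-keto ester, which proceeds under neutral conditions that leave the enone untouched and creates no stereocentre.

Step 3
Reactants: 4 4,4-dimethylcyclohept-2-en-1-one; 5 hex-1-yne
Product: 7 {[(3R)-3-[(E)-hex-1-enyl]-4,4-dimethylcyclohept-1-en-1-yl]oxy}trimethylsilane, via (E)-hex-1-enylzirconocene chloride 6 (not isolated)
Conditions: 5, Cp2Zr(H)Cl, THF, rt; then 4, [Rh(cod)(MeCN)2]BF4 (5 mol %), (S)-BINAP (6 mol %), TMSCl, THF, rt
Reagents that add atoms: chlorotrimethylsilane C[Si](C)(C)Cl; zirconocene chloride hydride [H][Zr](Cl)(C1C=CC=C1)C1C=CC=C1 (gives the zirconium of 6 only)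
Why: Hydrozirconation gives the (E)-alkenyl metal, which transmetalates to monovalent rhodium, and the (S)-BINAP–rhodium alkenyl species should add 1,4 to one enone face (asymmetric conjugate addition of the Hayashi type) and set C7 as (R), while TMSCl traps the enolate regiospecifically at the C2–C1 position.

Step 4
Reactants: 7 {[(3R)-3-[(E)-hex-1-enyl]-4,4-dimethylcyclohept-1-en-1-yl]oxy}trimethylsilane
Product: 9 (2R,3R)-2-allyl-3-[(E)-hex-1-enyl]-4,4-dimethylcycloheptan-1-one (trans), via lithium enolate 8 (not isolated)
Conditions: MeLi, THF, 0 °C; then allyl iodide, DMPU, −78 to −20 °C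
Reagents that add atoms: allyl iodide C=CCI; methyllithium [Li]C (gives the lithium of 8 only)
Why: Cleavage of the silyl enol ether by MeLi releases the regiodefined lithium enolate, whose SN2 allylation should occur anti to the neighbouring alkenyl group and set C1 as (R), trans to C7.

Step 5
Reactants: 9 (2R,3R)-2-allyl-3-[(E)-hex-1-enyl]-4,4-dimethylcycloheptan-1-one
Product: 10 (1R,7R)-6,6-dimethylbicyclo[5.3.0]dec-8-en-2-one (trans-fused)
Conditions: second-generation Grubbs catalyst (5 mol %), CH2Cl2, 40 °C
Reagents that add atoms: none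
Why: Ring-closing metathesis in which the ruthenium carbene loads on the terminal allyl group and closes the five-membered ring onto the internal alkene with loss of hex-1-ene, under neutral conditions that leave the epimerisable C1 untouched.

Step 6
Reactants: 10 (1R,7R)-6,6-dimethylbicyclo[5.3.0]dec-8-en-2-one
Product: 11 (1R,2R,7R)-2,6,6-trimethylbicyclo[5.3.0]dec-8-en-2-ol (OH cis to H-1)
Conditions: MeAl(OAr)2 (Ar = 2,6-di-tert-butyl-4-methylphenyl, made from Me3Al and ArOH, 3 equiv), toluene, −78 °C; MeLi, −78 °C; cold 1 M HCl work-up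
Reagents that add atoms: methyllithium [Li]C
Why: Amphiphilic carbonyl alkylation, in which the bulky aluminium Lewis acid should occupy the open equatorial side of the ketone so that MeLi is forced onto the axial face (the face of H-7), leaving the C2 hydroxyl equatorial and cis to H-1, i.e. (2R).

Step 7
Reactants: 11 (1R,2R,7R)-2,6,6-trimethylbicyclo[5.3.0]dec-8-en-2-ol
Product: 12 9-chloro-2,6,6,9-tetramethyltricyclo[5.4.0.0(8,10)]undecan-2-ol (cyclopropane syn to H-7, chlorine endo over the five-membered ring, methyl exo)
Conditions: MeCHCl2 (excess), n-BuLi (excess, slow addition), Et2O, −40 to −30 °C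
Reagents that add atoms: 1,1-dichloroethane CC(Cl)Cl
Why: Chloro(methyl)carbenoid cyclopropanation (α-elimination of 1,1-dichloroethyllithium, stereospecific syn addition) should occur on the alkene face anti to C6 with the smaller chlorine endo, the hindered tertiary lithium alkoxide being as inert to halocarbenes as tert-butoxide; the cyclopropane face has no consequence for step 9, but any exo-chloro epimer formed is lost because it cannot ionise there.

Step 8
Reactants: 13 3-hydroxy-4-methoxybenzoic acid (isovanillic acid)
Product: 15 3-(tert-butyldimethylsilyloxy)-4-methoxybenzoic acid, via bis-silylated isovanillate 14 (not isolated)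
Conditions: TBSCl (2.5 equiv), imidazole, DMF, rt; then AcOH–THF–H2O, rt
Reagents that add atoms: tert-butyldimethylsilyl chloride CC(C)(C)[Si](C)(C)Cl
Why: Exhaustive silylation followed by selective hydrolysis of the far more labile silyl ester leaves only the phenol masked, so that neither phenol O-alkylation nor oxidation by silver can interfere in step 9.

Step 9
Reactants: 12 9-chloro-2,6,6,9-tetramethyltricyclo[5.4.0.0(8,10)]undecan-2-ol; 15 3-(tert-butyldimethylsilyloxy)-4-methoxybenzoic acid
Product: 18 (1R,2R,7R,10R)-2-hydroxy-2,6,6,9-tetramethylbicyclo[5.4.0]undec-8-en-10-yl 3-(tert-butyldimethylsilyloxy)-4-methoxybenzoate, via silver carboxylate 16 (not isolated), via allyl cation 17 (not isolated)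
Conditions: 15, Ag2O, MeCN, dark, rt, then evaporation to dryness; 12, 4 Å molecular sieves, toluene, 70 °C, dark
Reagents that add atoms: disilver oxide [Ag+].[Ag+].[O-2] (gives the silver of 16 only)
Why: Monovalent silver abstracts the endo chloride of 12 while the C8–C10 σ bond opens in the disrotatory sense that turns both ring bonds inward (2π electrocyclic cyclopropyl-to-allyl cation opening, Woodward–Hoffmann–DePuy rule), so the five-membered ring takes up C9 and becomes the 2-methylcyclohexenyl cation 17. The closest known reaction type is the silver-carboxylate-promoted ring expansion of 6-halobicyclo[3.1.0]hexanes to cyclohex-2-enyl esters. No ring is closed: ring A arises by cleavage of the zero-atom bridge of the bicyclo[3.1.0]hexane, and both cyclopropane-face isomers of 12 converge on 17. The needed regioselectivity (C10 against C8) should come from the quaternary C6 on C7, which makes C8 neopentyl-like, whereas C10 is flanked only by the C11 methylene. The C10 stereocentre should be set by pseudoaxial attack on the sofa-shaped cation locked by the trans fusion, on the face of H-1, which leads directly to the half-chair and places the ester free of A(1,2) strain with the C9 methyl, giving (10R). The C2 hydroxyl cannot reach C8 or C10 because C2 is held equatorial by the trans fusion, and the exo-chloro epimer cannot ionise.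

Step 10
Reactants: 18 (1R,2R,7R,10R)-2-hydroxy-2,6,6,9-tetramethylbicyclo[5.4.0]undec-8-en-10-yl 3-(tert-butyldimethylsilyloxy)-4-methoxybenzoate
Product: 19 (1R,2R,7R,10R)-2-hydroxy-2,6,6,9-tetramethylbicyclo[5.4.0]undec-8-en-10-yl 3-hydroxy-4-methoxybenzoate (CNP0210711.2)
Conditions: TBAF, AcOH, THF, 0 °C
Reagents that add atoms: none
Why: Fluoride-mediated cleavage of the aryl silyl ether, buffered with acetic acid so that the phenoxide cannot attack the allylic ester, touches no stereocentre.

Compound list
1 | 4,4-dimethylcyclohex-2-en-1-one | CC1(C)CCC(=O)C=C1 | starting material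
2 | ethyl diazoacetate | CCOC(=O)C=[N+]=[N-] | starting material
3 | ethyl 5,5-dimethyl-2-oxocyclohept-3-ene-1-carboxylate (racemic, enolisable centre) | CCOC(=O)C1CCC(C)(C)C=CC1=O | intermediate
4 | 4,4-dimethylcyclohept-2-en-1-one | CC1(C)CCCC(=O)C=C1 | intermediate
5 | hex-1-yne | CCCCC#C | starting material
6 | (E)-hex-1-enylzirconocene chloride | CCCC/C=C/[Zr](Cl)(C1C=CC=C1)C1C=CC=C1 | intermediate
7 | {[(3R)-3-[(E)-hex-1-enyl]-4,4-dimethylcyclohept-1-en-1-yl]oxy}trimethylsilane | C[Si](C)(C)OC1=C[C@@H](/C=C/CCCC)C(C)(C)CCC1 | intermediate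
8 | lithium (3R)-3-[(E)-hex-1-enyl]-4,4-dimethylcyclohept-1-en-1-olate | [Li+].[O-]C1=C[C@@H](/C=C/CCCC)C(C)(C)CCC1 | intermediate
9 | (2R,3R)-2-allyl-3-[(E)-hex-1-enyl]-4,4-dimethylcycloheptan-1-one | C=CC[C@@H]1[C@@H](/C=C/CCCC)C(C)(C)CCCC1=O | intermediate
10 | (1R,7R)-6,6-dimethylbicyclo[5.3.0]dec-8-en-2-one, trans-fused | C1C[C@@H]2[C@@H](C=1)C(C)(C)CCCC2=O | intermediate
11 | (1R,2R,7R)-2,6,6-trimethylbicyclo[5.3.0]dec-8-en-2-ol, OH cis to H-1 | C1C[C@@H]2[C@@H](C=1)C(C)(C)CCC[C@@]2(C)O | intermediate
12 | 9-chloro-2,6,6,9-tetramethyltricyclo[5.4.0.0(8,10)]undecan-2-ol, cyclopropane syn to H-7, Cl endo, CH3 exo | C[C@]1(Cl)[C@H]2C[C@@H]3[C@@H]([C@@H]12)C(C)(C)CCC[C@@]3(C)O | intermediate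
13 | 3-hydroxy-4-methoxybenzoic acid | COc1ccc(C(=O)O)cc1O | starting material
14 | tert-butyldimethylsilyl 3-(tert-butyldimethylsilyloxy)-4-methoxybenzoate | COc1ccc(C(=O)O[Si](C)(C)C(C)(C)C)cc1O[Si](C)(C)C(C)(C)C | intermediate
15 | 3-(tert-butyldimethylsilyloxy)-4-methoxybenzoic acid | COc1ccc(C(=O)O)cc1O[Si](C)(C)C(C)(C)C | intermediate
16 | silver 3-(tert-butyldimethylsilyloxy)-4-methoxybenzoate | COc1ccc(C(=O)[O-])cc1O[Si](C)(C)C(C)(C)C.[Ag+] | intermediate
17 | (1R,2R,7R)-2-hydroxy-2,6,6,9-tetramethylbicyclo[5.4.0]undec-8-en-10-ylium (allyl cation C8–C9–C10) | [CH+]1C[C@@H]2[C@@H](C=C1C)C(C)(C)CCC[C@@]2(C)O | intermediate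
18 | (1R,2R,7R,10R)-2-hydroxy-2,6,6,9-tetramethylbicyclo[5.4.0]undec-8-en-10-yl 3-(tert-butyldimethylsilyloxy)-4-methoxybenzoate | COc1ccc(C(=O)O[C@@H]2C[C@@H]3[C@@H](C=C2C)C(C)(C)CCC[C@@]3(C)O)cc1O[Si](C)(C)C(C)(C)C | intermediate
19 | (1R,2R,7R,10R)-2-hydroxy-2,6,6,9-tetramethylbicyclo[5.4.0]undec-8-en-10-yl 3-hydroxy-4-methoxybenzoate | COc1ccc(C(=O)O[C@@H]2C[C@@H]3[C@@H](C=C2C)C(C)(C)CCC[C@@]3(C)O)cc1O | target

Total step count: 10. Longest linear sequence: 9 (steps 1–7, 9 and 10). Step 8 is a one-step side branch.

Steps most likely to fail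

Step 9.
- What may go wrong: the cation may lose a proton to give dienes; the bulky carboxylate may be captured on the wrong face or at C8; the chloride may ionise slowly.
- Fallback: the ring expansion is kept, but the ester bond is made afterwards with stereochemical correction. It sets out from 12. AgNO3 in aqueous acetone should give the ring-expanded C10-epimeric allylic alcohols F1. MnO2 in CH2Cl2 oxidises them to the single enone F2. NaBH4/CeCl3·7H2O in MeOH (Luche reduction, axial hydride delivery) should give the pseudoequatorial (10S)-allylic alcohol F3. Mitsunobu esterification of F3 with acid 15 (PPh3, DIAD, THF) inverts C10 and comes back to the route at 18.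

Step 7.
- What may go wrong: cyclopropanation of the hindered, unactivated alkene may be slower than the 1,2-hydride shift of the carbenoid; the exo-chloro epimer, which cannot ionise, may form; the alkoxide may consume the carbenoid.
- Fallback: the methyl group is brought in only after the ring expansion. It sets out from 11. CHBr3, 50% aqueous NaOH and BnEt3NCl (phase-transfer dibromocarbene addition, tolerant of the free tertiary alcohol) should give the dibromocyclopropane F4, which always carries an endo bromide. Silver carboxylate 16 in toluene then expands the ring in the same manner to the 9-bromo allylic ester F5. Negishi methylation of the alkenyl bromide (MeZnCl, Pd(dppf)Cl2, THF) comes back to the route at 18.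

Step 6.
- What may go wrong: methyl may be delivered equatorially if the aluminium reagent binds the flanked ketone poorly; enolisation may epimerise C1.

Further compounds
F1 | step 9 | (1R,2R,7R)-2,6,6,9-tetramethylbicyclo[5.4.0]undec-8-ene-2,10-diol, C10 epimers | OC1C[C@@H]2[C@@H](C=C1C)C(C)(C)CCC[C@@]2(C)O
F2 | step 9 | (1R,2R,7R)-2-hydroxy-2,6,6,9-tetramethylbicyclo[5.4.0]undec-8-en-10-one | O=C1C[C@@H]2[C@@H](C=C1C)C(C)(C)CCC[C@@]2(C)O
F3 | step 9 | (1R,2R,7R,10S)-2,6,6,9-tetramethylbicyclo[5.4.0]undec-8-ene-2,10-diol | O[C@H]1C[C@@H]2[C@@H](C=C1C)C(C)(C)CCC[C@@]2(C)O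
F4 | step 7 | 9,9-dibromo-2,6,6-trimethyltricyclo[5.4.0.0(8,10)]undecan-2-ol, cyclopropane syn to H-7 | BrC1(Br)[C@H]2C[C@@H]3[C@@H]([C@@H]12)C(C)(C)CCC[C@@]3(C)O
F5 | step 7 | (1R,2R,7S,10R)-9-bromo-2-hydroxy-2,6,6-trimethylbicyclo[5.4.0]undec-8-en-10-yl 3-(tert-butyldimethylsilyloxy)-4-methoxybenzoate | COc1ccc(C(=O)O[C@@H]2C[C@@H]3[C@@H](C=C2Br)C(C)(C)CCC[C@@]3(C)O)cc1O[Si](C)(C)C(C)(C)C
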